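The runs were generated by integration for an exercise, and the scatter is random.

Turn the readings into one time constant.

the same everywhere: L 2.4 µM
- Thursday's: Z 12 mM; D 12 mM; run made earlier
- Monday's: Z 12 mM; D 8 mM; run made earlier
- Wednesday's: Z 12 mM; D 18 mM; run made earlier
- Saturday's: Z 18 mM; D 12 mM; run made earlier
- spring: Z 12 mM (fed, over 15 h); D 12.0 mM; all else is in the flask from the start; the feed brings no volume worth counting; time 40 h
- dawn: Z 12 mM; D 12.0 mM; everything together at the start; time 40 h
- autumn: Z 12 mM (in portions, 2, over 15 h); D 12.0 mM; first portion at the start, last at 15 h; time 40 h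
- winter: Z 12 mM; D 12.0 mM (fed, over 15 h); all else is in the flask from the start; the feed brings no volume worth counting; time 40 h

- Thursday's (time / h: G / %, Z / %): 6.00: 9, 94; 12.0: 13, 90; 20.0: 18, 80; 25.0: 25, 75
- Monday's (time / h: G / %, Z / %): 6.00: 10, 91; 15.0: 22, 79; 30.0: 39, 60; 50.0: 59, 41
- Wednesday's (time / h: G / %, Z / %): 4.00: 3, 93; 8.00: 8, 95; 20.0: 14, 88; 50.0: 32, 68
- Saturday's (time / h: G / %, Z / %): 6.00: 6, 93; 15.0: 19, 85; 30.0: 29, 73; 50.0: 46, 56

(scatter of a reading: 1.5 percentage points)

- the analysis behind the earlier runs scatters by 1.5 percentage points, standard deviation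
- steps thought possible: E -> L + G; 2 Q <-> X; D + L <-> Q; Z + L <-> E; Q -> L + J

- the flask that comes out highest in amount of G, in percent of the Z charged, or "all alike" when all lie within 1.5 percentage points (spring / dawn / autumn / winter / all alike)
- G at the end, in percent of the Z charged, spring
- G at the end, in percent of the Z charged, dawn
- G at the end, in percent of the Z charged, autumn
- G at the end, in percent of the Z charged, winter

Read a first-order constant for Z from the last point of each run. Thursday's gives 0.0115 h⁻¹, and Saturday's, with more Z charged, gives 0.0116 h⁻¹, about the same, so treat Z as pseudo-first-order.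

Now ask what D does. Monday's gives 0.0178 h⁻¹ and Wednesday's 0.00771 h⁻¹, so the constant falls as D rises. Multiply each constant by its D: Monday's gives 0.143 mM h⁻¹, Wednesday's 0.139 mM h⁻¹ and Thursday's 0.138 mM h⁻¹. Call this reading the clock product, the first-order constant of Z times the D in the flask. The time constant of Z is then D divided by it, 86.9 h at the charge of dawn, so dawn reaches about 36.9% of G.

Does holding Z back pay? Each part of Z decays on the same clock, so spring and autumn both start their average portion 7.50 h late. That lowers them to about 31.2%, less than dawn.

Does holding D back pay? In winter D is fed at a steady rate, so take its mean over the feed as half the charge. Reckon the feed at that mean D and the rest of the time at the charge: this estimate gives winter about 46.9%. That beats dawn by 10 percentage points, well beyond the margin, so expect winter highest.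

The forecast gives 31%, 37%, 31% and 53% for spring, dawn, autumn and winter, above my estimate for winter, with a low-D term it calls “poorly known, and the main uncertainty”.

Winter gives 54.5% of G, against 37.7% for dawn, 32.1% for spring and 31.9% for autumn.

E → L + G (k = 2500 h⁻¹); 2 Q ⇌ X (K = 7.80 × 10⁵ M⁻¹, k = 9.00 × 10⁵ M⁻¹ h⁻¹); D + L ⇌ Q (K = 490 M⁻¹, k = 2.10 × 10⁵ M⁻¹ h⁻¹); Z + L ⇌ E (K = 27.0 M⁻¹, k = 7.80 × 10⁵ M⁻¹ h⁻¹); Q → L + J (k = 55.0 h⁻¹) Mean D in winter over the feed stood at 5.70 mM. Start the clock from the 61.5% of Z in winter at 15.0 h: it gives 46.1% at 40 h, and the flask holds 45.5%. For the neighbour of winter charged with 20 mM of D, the same estimate on mean D is 31.6%, and that neighbour gives 40.7% of G.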